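**Plan**

- Ring A is read round the ring as its prenyl-bearing carbon, pyran-oxygen carbon, pyran-olefin carbon, hydroxyl carbon, carboxyl-bearing carbon and ether-oxygen carbon; ring B as its ether-oxygen carbon, its CH, its hydroxyl carbon, pyran-oxygen carbon, pyran-olefin carbon and ester-oxygen carbon; ring C is the seven-membered lactone between them.
- Cuts, in order: the ester C–O bond of ring C; the ring A pyran (its O–C and C–C bonds to a 3-methyl-2-butenal unit); ring A itself at three bonds (pyran-oxygen carbon to prenyl-bearing carbon, ether-oxygen carbon to carboxyl-bearing carbon, pyran-oxygen carbon to pyran-olefin carbon); then the alkynyl ether (prenyl–C and O–C bonds) and the ring B pyran.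
- Enabling feature: round ring A the three oxygen-bearing carbons alternate with the three carbon-bearing ones, and the oxygen on the ether-oxygen carbon is the bridge to ring B. Ring A is therefore the benzannulation product of an ester-bearing vinylketene (four carbons: pyran-oxygen, pyran-olefin, hydroxyl, carboxyl-bearing) and an alkynyl ether of the ring B phenol (two carbons: prenyl-bearing, ether-oxygen).
- Forward order: ring B pyran, ynol ether, ring A by benzannulation, ring A pyran, acid and phenols set free, ring C by lactonisation.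
- Stereochemistry: the target has no stereocentre; the only chiral intermediate, the vinylcyclobutenone of the key step, is racemic and aromatises.

Key step: step 8

Assumption: the diethyl acetal of 3-methyl-2-butenal and methyl 4,4-dimethoxy-3-oxopentanoate are bought as such, and ring C is closed from the free acid because replacing the methanol of a methyl ester by a phenol is uphill.

**Route**

Step 1
Reactants: 1 2,5-dihydroxy-1,4-benzoquinone
Product: 3 2,5-bis(methoxymethoxy)benzene-1,4-diol, via quinone diether 2 (not isolated)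
Conditions: MOMCl (2.4 equiv), i-Pr2NEt (2.6 equiv), CH2Cl2, 0 °C to rt; then aq. Na2S2O4, EtOAc, rt
Reagents that add atoms: chloromethyl methyl ether, COCCl
Why: The hydroxyquinone is a vinylogous carboxylic acid whose ammonium salt should be O-alkylated by the oxocarbenium-like chloride to the para-quinone diether (Williamson-type O-alkylation), and dithionite reduction of the quinone then turns the two carbonyl oxygens into the free para phenols.

Step 2
Reactants: 3 2,5-bis(methoxymethoxy)benzene-1,4-diol; 4 1,1-diethoxy-3-methylbut-2-ene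
Product: 5 5,8-bis(methoxymethoxy)-2,2-dimethyl-2H-chromen-6-ol
Conditions: 4 (0.8 equiv), 3-picoline, p-xylene, 140 °C, Ar
Reagents that add atoms: none
Why: Pyridine-base chromenylation of a phenol with an enal acetal (acetal exchange, loss of ethanol, ortho-quinone methide, oxa-6π electrocyclisation) can only use the one free ortho carbon of each phenol, and keeping the acetal limiting should hold the symmetric diol to a single annulation.

Step 3
Reactants: 5 5,8-bis(methoxymethoxy)-2,2-dimethyl-2H-chromen-6-ol; 6 trichloroethylene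
Product: 7 6-{[(E)-1,2-dichloroethenyl]oxy}-5,8-bis(methoxymethoxy)-2,2-dimethyl-2H-chromene
Conditions: K2CO3, DMF, 70 °C
Reagents that add atoms: none
Why: The phenoxide adds anti to dichloroacetylene formed in the flask from trichloroethylene, the standard addition route to aryl (E)-1,2-dichlorovinyl ethers.

Step 4
Reactants: 7 6-{[(E)-1,2-dichloroethenyl]oxy}-5,8-bis(methoxymethoxy)-2,2-dimethyl-2H-chromene; 8 prenyl bromide
Product: 10 5,8-bis(methoxymethoxy)-2,2-dimethyl-6-[(5-methylhex-4-en-1-yn-1-yl)oxy]-2H-chromene, via lithium aryloxyacetylide 9 (not isolated)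
Conditions: n-BuLi (2.2 equiv), THF, −78 to −40 °C; then 8, DMPU, −78 °C to rt
Reagents that add atoms: none
Why: Dehydrochlorination followed by chlorine–lithium exchange gives the lithium aryloxyacetylide, and its nucleophilic substitution at the primary carbon of prenyl bromide should give the skipped enyne (dichlorovinyl ether route to ynol ethers).

Step 5
Reactants: 11 methyl 4,4-dimethoxy-3-oxopentanoate
Product: 12 methyl 2-diazo-4,4-dimethoxy-3-oxopentanoate
Conditions: 4-acetamidobenzenesulfonyl azide, Et3N, MeCN, 0 °C to rt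
Reagents that add atoms: 4-acetamidobenzenesulfonyl azide, CC(=O)Nc1ccc(cc1)S(=O)(=O)N=[N+]=[N-]
Why: Regitz diazo transfer to the active methylene of a beta-keto ester is reliable and leaves the ketal untouched.

Step 6
Reactants: 12 methyl 2-diazo-4,4-dimethoxy-3-oxopentanoate
Product: 13 methyl 2-diazo-3,4-dioxopentanoate
Conditions: TFA/H2O (9:1), CH2Cl2, 0 °C to rt; azeotropic drying with toluene
Reagents that add atoms: water, O
Why: Acid-catalysed ketal hydrolysis should free the ketone, since a diazo group flanked by two carbonyls tolerates aqueous trifluoroacetic acid.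

Step 7
Reactants: 13 methyl 2-diazo-3,4-dioxopentanoate
Product: 14 methyl 2-diazo-3-oxo-4-[(triisopropylsilyl)oxy]pent-4-enoate
Conditions: TIPSOTf, Et3N, CH2Cl2, 0 °C
Reagents that add atoms: triisopropylsilyl trifluoromethanesulfonate, CC(C)[Si](OS(=O)(=O)C(F)(F)F)(C(C)C)C(C)C
Why: Silyl enol ether formation by soft enolisation can only take place at the methyl group of the 1,2-dione, the single enolisable position of 13.

Step 8
Reactants: 14 methyl 2-diazo-3-oxo-4-[(triisopropylsilyl)oxy]pent-4-enoate; 10 5,8-bis(methoxymethoxy)-2,2-dimethyl-6-[(5-methylhex-4-en-1-yn-1-yl)oxy]-2H-chromene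
Product: 19 methyl 2-{[5,8-bis(methoxymethoxy)-2,2-dimethyl-2H-chromen-6-yl]oxy}-4-hydroxy-3-(3-methylbut-2-en-1-yl)-6-[(triisopropylsilyl)oxy]benzoate, via vinylketene 15 (not isolated), via vinylcyclobutenone 16 (not isolated), via dienylketene 17 (not isolated), via cyclohexadienone 18 (not isolated)
Conditions: 14 (1.5 equiv), hν (365 nm), degassed CH2Cl2, rt; then toluene, 80 °C
Reagents that add atoms: none
Why: Light expels dinitrogen from 14 and the siloxyvinyl group shifts from the ketone carbon to the diazo carbon (photochemical Wolff rearrangement), giving vinylketene 15 with the ester on its alpha-carbon. Ynol ether 10 should then add across the ketene C=C in a [2+2] cycloaddition whose regiochemistry follows the polarisation of the alkyne: the prenyl-bearing alkyne carbon, beta to oxygen and nucleophilic, bonds to the ketene carbonyl carbon and the aryloxy carbon bonds to the ester-bearing carbon, giving 16. Four-electron conrotatory opening of 16 to dienylketene 17 and six-electron disrotatory electrocyclisation, which joins the ketene carbon to the terminal methylene, close ring A as cyclohexadienone 18, and this tautomerises to phenol 19; the sequence is the Danheiser benzannulation in its photochemical variant. No stereocentre results, because the quaternary carbon of racemic 16 becomes sp2 on ring opening. The step needs the [2+2] addition to outrun capture of 15 through its ester carbonyl as a heterodiene and through the prenyl and chromene olefins; the ynol ether is by far the most ketenophilic pi bond present, its aryloxy donor should favour a concerted [2+2] over a zwitterion that the ester oxygen could trap, and alkenyl rather than methoxy migrates in the Wolff step. Irradiation at 365 nm is chosen to reach the diazo enone while lying beyond the absorption of the ring B chromene, and the phenol is set free only in the dark heating stage, when no ketene is left to acylate it.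

Step 9
Reactants: 19 methyl 2-{[5,8-bis(methoxymethoxy)-2,2-dimethyl-2H-chromen-6-yl]oxy}-4-hydroxy-3-(3-methylbut-2-en-1-yl)-6-[(triisopropylsilyl)oxy]benzoate; 4 1,1-diethoxy-3-methylbut-2-ene
Product: 20 methyl 7-{[5,8-bis(methoxymethoxy)-2,2-dimethyl-2H-chromen-6-yl]oxy}-2,2-dimethyl-8-(3-methylbut-2-en-1-yl)-5-[(triisopropylsilyl)oxy]-2H-chromene-6-carboxylate
Conditions: 4 (2 equiv), 3-picoline, p-xylene, 140 °C
Reagents that add atoms: none
Why: The same enal acetal chromenylation, known for phenols with a para ester, has a single outcome here because the phenol has only one free ortho carbon (the other carries the prenyl group) and the second ring A oxygen is silylated.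

Step 10
Reactants: 20 methyl 7-{[5,8-bis(methoxymethoxy)-2,2-dimethyl-2H-chromen-6-yl]oxy}-2,2-dimethyl-8-(3-methylbut-2-en-1-yl)-5-[(triisopropylsilyl)oxy]-2H-chromene-6-carboxylate
Product: 21 7-{[5,8-bis(methoxymethoxy)-2,2-dimethyl-2H-chromen-6-yl]oxy}-5-hydroxy-2,2-dimethyl-8-(3-methylbut-2-en-1-yl)-2H-chromene-6-carboxylic acid
Conditions: KOH, DMSO/H2O, 90 °C; then aq. HCl to pH 3, 0 °C
Reagents that add atoms: potassium hydroxide, [K+].[OH-]
Why: Saponification with KOH in aqueous DMSO is the usual answer to doubly ortho-substituted methyl benzoates, hydroxide also cleaves the aryl silyl ether, and the acetals, chromenes and prenyl group are inert to base.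

Step 11
Reactants: 21 7-{[5,8-bis(methoxymethoxy)-2,2-dimethyl-2H-chromen-6-yl]oxy}-5-hydroxy-2,2-dimethyl-8-(3-methylbut-2-en-1-yl)-2H-chromene-6-carboxylic acid
Product: 22 7-[(5,8-dihydroxy-2,2-dimethyl-2H-chromen-6-yl)oxy]-5-hydroxy-2,2-dimethyl-8-(3-methylbut-2-en-1-yl)-2H-chromene-6-carboxylic acid
Conditions: HCl (3 M aq.), MeOH/THF, rt, Ar
Reagents that add atoms: none
Why: Acid-catalysed acetal exchange with methanol removes both methoxymethyl ethers at room temperature, conditions under which dimethylchromenes are known to survive and the hindered acid is not esterified.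

Step 12
Reactants: 22 7-[(5,8-dihydroxy-2,2-dimethyl-2H-chromen-6-yl)oxy]-5-hydroxy-2,2-dimethyl-8-(3-methylbut-2-en-1-yl)-2H-chromene-6-carboxylic acid
Product: 23 garcinisidone C
Conditions: EDC·HCl, DMAP (cat.), CH2Cl2/THF (high dilution), 0 °C to rt, Ar
Reagents that add atoms: none
Why: Carbodiimide lactonisation of a 2-(2-hydroxyaryloxy)benzoic acid is the classical depsidone ring closure, and only the ring B hydroxyl ortho to the diaryl ether oxygen can reach the activated carboxyl, so the seven-membered ring C should form selectively.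

**Compound list**

1 | 2,5-dihydroxy-1,4-benzoquinone | O=C1C=C(O)C(=O)C=C1O | starting material
2 | 2,5-bis(methoxymethoxy)-1,4-benzoquinone | O=C1C=C(OCOC)C(=O)C=C1OCOC | intermediate
3 | 2,5-bis(methoxymethoxy)benzene-1,4-diol | Oc1cc(OCOC)c(O)cc1OCOC | intermediate
4 | 1,1-diethoxy-3-methylbut-2-ene (diethyl acetal of 3-methyl-2-butenal) | CCOC(OCC)C=C(C)C | starting material
5 | 5,8-bis(methoxymethoxy)-2,2-dimethyl-2H-chromen-6-ol (ring B phenol) | Oc1cc(OCOC)c2OC(C)(C)C=Cc2c1OCOC | intermediate
6 | trichloroethylene | ClC=C(Cl)Cl | starting material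
7 | 6-{[(E)-1,2-dichloroethenyl]oxy}-5,8-bis(methoxymethoxy)-2,2-dimethyl-2H-chromene | Cl/C=C(/Cl)Oc1cc(OCOC)c2OC(C)(C)C=Cc2c1OCOC | intermediate
8 | prenyl bromide (1-bromo-3-methylbut-2-ene) | CC(C)=CCBr | starting material
9 | lithium 2-{[5,8-bis(methoxymethoxy)-2,2-dimethyl-2H-chromen-6-yl]oxy}ethynide | [Li]C#COc1cc(OCOC)c2OC(C)(C)C=Cc2c1OCOC | intermediate
10 | 5,8-bis(methoxymethoxy)-2,2-dimethyl-6-[(5-methylhex-4-en-1-yn-1-yl)oxy]-2H-chromene (ring B ynol ether) | CC(C)=CCC#COc1cc(OCOC)c2OC(C)(C)C=Cc2c1OCOC | intermediate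
11 | methyl 4,4-dimethoxy-3-oxopentanoate | COC(=O)CC(=O)C(C)(OC)OC | starting material
12 | methyl 2-diazo-4,4-dimethoxy-3-oxopentanoate | COC(=O)C(=[N+]=[N-])C(=O)C(C)(OC)OC | intermediate
13 | methyl 2-diazo-3,4-dioxopentanoate | COC(=O)C(=[N+]=[N-])C(=O)C(C)=O | intermediate
14 | methyl 2-diazo-3-oxo-4-[(triisopropylsilyl)oxy]pent-4-enoate | COC(=O)C(=[N+]=[N-])C(=O)C(=C)O[Si](C(C)C)(C(C)C)C(C)C | intermediate
15 | methyl 2-(oxomethylidene)-3-[(triisopropylsilyl)oxy]but-3-enoate (vinylketene) | COC(=O)C(=C=O)C(=C)O[Si](C(C)C)(C(C)C)C(C)C | intermediate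
16 | methyl 2-{[5,8-bis(methoxymethoxy)-2,2-dimethyl-2H-chromen-6-yl]oxy}-3-(3-methylbut-2-en-1-yl)-4-oxo-1-{1-[(triisopropylsilyl)oxy]ethenyl}cyclobut-2-ene-1-carboxylate (racemic vinylcyclobutenone) | COC(=O)C1(C(=C)O[Si](C(C)C)(C(C)C)C(C)C)C(=O)C(CC=C(C)C)=C1Oc1cc(OCOC)c2OC(C)(C)C=Cc2c1OCOC | intermediate
17 | (Z)-dienylketene from ring opening of 16: ketene carbon on the prenyl-bearing carbon, then C(O-aryl)=C(CO2Me) carrying the siloxyvinyl group cis to the ketene arm | O=C=C(CC=C(C)C)/C(Oc1cc(OCOC)c2OC(C)(C)C=Cc2c1OCOC)=C(/C(=O)OC)C(=C)O[Si](C(C)C)(C(C)C)C(C)C | intermediate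
18 | cyclohexa-2,4-dienone tautomer of 19 (ring CH2 next to the ring ketone) | O=C1CC(O[Si](C(C)C)(C(C)C)C(C)C)=C(C(=O)OC)C(Oc2cc(OCOC)c3OC(C)(C)C=Cc3c2OCOC)=C1CC=C(C)C | intermediate
19 | methyl 2-{[5,8-bis(methoxymethoxy)-2,2-dimethyl-2H-chromen-6-yl]oxy}-4-hydroxy-3-(3-methylbut-2-en-1-yl)-6-[(triisopropylsilyl)oxy]benzoate | COC(=O)c1c(O[Si](C(C)C)(C(C)C)C(C)C)cc(O)c(CC=C(C)C)c1Oc1cc(OCOC)c2OC(C)(C)C=Cc2c1OCOC | intermediate
20 | methyl 7-{[5,8-bis(methoxymethoxy)-2,2-dimethyl-2H-chromen-6-yl]oxy}-2,2-dimethyl-8-(3-methylbut-2-en-1-yl)-5-[(triisopropylsilyl)oxy]-2H-chromene-6-carboxylate | COC(=O)c1c(O[Si](C(C)C)(C(C)C)C(C)C)c2C=CC(C)(C)Oc2c(CC=C(C)C)c1Oc1cc(OCOC)c2OC(C)(C)C=Cc2c1OCOC | intermediate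
21 | 7-{[5,8-bis(methoxymethoxy)-2,2-dimethyl-2H-chromen-6-yl]oxy}-5-hydroxy-2,2-dimethyl-8-(3-methylbut-2-en-1-yl)-2H-chromene-6-carboxylic acid | OC(=O)c1c(O)c2C=CC(C)(C)Oc2c(CC=C(C)C)c1Oc1cc(OCOC)c2OC(C)(C)C=Cc2c1OCOC | intermediate
22 | 7-[(5,8-dihydroxy-2,2-dimethyl-2H-chromen-6-yl)oxy]-5-hydroxy-2,2-dimethyl-8-(3-methylbut-2-en-1-yl)-2H-chromene-6-carboxylic acid | OC(=O)c1c(O)c2C=CC(C)(C)Oc2c(CC=C(C)C)c1Oc1cc(O)c2OC(C)(C)C=Cc2c1O | intermediate
23 | garcinisidone C | CC(C)=CCc1c2c(c(O)c3c1Oc1cc(O)c4c(c1OC3=O)C=CC(C)(C)O4)C=CC(C)(C)O2 | target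

**Totals and risks**

Total steps: 12. Longest linear sequence: 9 steps (steps 1 to 4 and 8 to 12); the diazo partner takes 3 steps (5 to 7).

Steps most likely to fail:

Step 8. The ester-bearing ketene may be captured through its ester carbonyl in a hetero-[4+2] addition to the ynol ether instead of the [2+2] addition. The ring B chromene may also be opened by the light, and excess ketene may acylate the new phenol.
Fallback: the carboxyl carbon is left out of the ketene and added once ring A exists. Butane-2,3-dione is silylated (TIPSOTf, Et3N) to 3-[(triisopropylsilyl)oxy]but-3-en-2-one F1. Its kinetic enolate (LiN(SiMe3)2, THF, −78 °C) is acylated with 2,2,2-trifluoroethyl trifluoroacetate to 1,1,1-trifluoro-5-[(triisopropylsilyl)oxy]hex-5-ene-2,4-dione F2. Diazo transfer with MsN3, Et3N and water in MeCN, with loss of the trifluoroacetyl group, gives 1-diazo-3-[(triisopropylsilyl)oxy]but-3-en-2-one F3. Irradiation of F3 with 10 and heating as in step 8 should give 3-(ring B aryloxy)-2-prenyl-5-[(triisopropylsilyl)oxy]phenol F4 through a vinylketene that has no carbonyl to act as a heterodiene. Chromenylation with 4 as in step 9 gives the silylated bis-chromene F5, and TBAF frees the ring A phenol at the 5-position of the new chromene to give chromen-5-ol F6. Ortho-formylation (MgCl2, Et3N, paraformaldehyde, MeCN, reflux) can only reach the one free carbon ortho to that phenol and gives salicylaldehyde F7. Pinnick oxidation (NaClO2, NaH2PO4, 2-methylbut-2-ene, t-BuOH/H2O) then gives acid 21. The fallback sets out from 10 and returns at 21.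

Step 4. The lithium acetylide may alkylate slowly or at the tertiary end of the allyl system, the skipped enyne may isomerise to an allene under the basic conditions, and n-BuLi may add to the ynol ether.
Fallback: the C–O bond is made instead by copper catalysis on a chain that already holds the prenyl unit. 4-Methylpent-3-en-1-ol is oxidised with Dess–Martin periodinane to 4-methylpent-3-enal F8. Ramirez olefination (CBr4, PPh3, CH2Cl2, 0 °C) gives 1,1-dibromo-5-methylhexa-1,4-diene F9. Coupling of F9 with phenol 5 (CuI, 2,2'-bipyridine, K3PO4, toluene, 110 °C) should give the (Z)-1-bromoenol ether F10. Anti elimination of HBr with KOtBu in THF at low temperature gives 10. The fallback sets out from 5 and returns at 10.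

Step 11. The electron-rich salicylic acid may lose carbon dioxide under acid, methanol or HCl may add to the chromene double bonds, and the freed ring B hydroquinone may be oxidised by air.
Fallback: the order of unmasking is reversed so that no free acid meets acid. Ester 20 is treated with HCl in MeOH/THF to give the bis-phenol methyl ester F11, with the ester and silyl ether intact. KOH in degassed aqueous DMSO containing Na2S2O4 then cleaves the silyl ether and the ester, and cold acidification gives 22. The fallback sets out from 20 and returns at 22.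

Further compounds
F1 | step 8 | 3-[(triisopropylsilyl)oxy]but-3-en-2-one | CC(=O)C(=C)O[Si](C(C)C)(C(C)C)C(C)C
F2 | step 8 | 1,1,1-trifluoro-5-[(triisopropylsilyl)oxy]hex-5-ene-2,4-dione | C=C(O[Si](C(C)C)(C(C)C)C(C)C)C(=O)CC(=O)C(F)(F)F
F3 | step 8 | 1-diazo-3-[(triisopropylsilyl)oxy]but-3-en-2-one | C=C(O[Si](C(C)C)(C(C)C)C(C)C)C(=O)C=[N+]=[N-]
F4 | step 8 | 3-{[5,8-bis(methoxymethoxy)-2,2-dimethyl-2H-chromen-6-yl]oxy}-2-(3-methylbut-2-en-1-yl)-5-[(triisopropylsilyl)oxy]phenol | CC(C)=CCc1c(O)cc(O[Si](C(C)C)(C(C)C)C(C)C)cc1Oc1cc(OCOC)c2OC(C)(C)C=Cc2c1OCOC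
F5 | step 8 | 7-{[5,8-bis(methoxymethoxy)-2,2-dimethyl-2H-chromen-6-yl]oxy}-2,2-dimethyl-8-(3-methylbut-2-en-1-yl)-5-[(triisopropylsilyl)oxy]-2H-chromene | CC(C)=CCc1c(Oc2cc(OCOC)c3OC(C)(C)C=Cc3c2OCOC)cc(O[Si](C(C)C)(C(C)C)C(C)C)c2C=CC(C)(C)Oc12
F6 | step 8 | 7-{[5,8-bis(methoxymethoxy)-2,2-dimethyl-2H-chromen-6-yl]oxy}-2,2-dimethyl-8-(3-methylbut-2-en-1-yl)-2H-chromen-5-ol | CC(C)=CCc1c(Oc2cc(OCOC)c3OC(C)(C)C=Cc3c2OCOC)cc(O)c2C=CC(C)(C)Oc12
F7 | step 8 | 7-{[5,8-bis(methoxymethoxy)-2,2-dimethyl-2H-chromen-6-yl]oxy}-5-hydroxy-2,2-dimethyl-8-(3-methylbut-2-en-1-yl)-2H-chromene-6-carbaldehyde | CC(C)=CCc1c(Oc2cc(OCOC)c3OC(C)(C)C=Cc3c2OCOC)c(C=O)c(O)c2C=CC(C)(C)Oc12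
F8 | step 4 | 4-methylpent-3-enal | CC(C)=CCC=O
F9 | step 4 | 1,1-dibromo-5-methylhexa-1,4-diene | CC(C)=CCC=C(Br)Br
F10 | step 4 | 6-{[(Z)-1-bromo-5-methylhexa-1,4-dien-1-yl]oxy}-5,8-bis(methoxymethoxy)-2,2-dimethyl-2H-chromene | CC(C)=CC/C=C(\Br)Oc1cc(OCOC)c2OC(C)(C)C=Cc2c1OCOC
F11 | step 11 | methyl 7-[(5,8-dihydroxy-2,2-dimethyl-2H-chromen-6-yl)oxy]-2,2-dimethyl-8-(3-methylbut-2-en-1-yl)-5-[(triisopropylsilyl)oxy]-2H-chromene-6-carboxylate | COC(=O)c1c(O[Si](C(C)C)(C(C)C)C(C)C)c2C=CC(C)(C)Oc2c(CC=C(C)C)c1Oc1cc(O)c2OC(C)(C)C=Cc2c1O
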